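The vessel is Tuesday's flask, closed and stirred at 5 °C with the gas held at 74 mM. You want a quick number, and your hunch is that its stall is equilibrium.

| flask | starting material | second substrate | gas | free catalyst | temperature | remark | time |
|---|---|---|---|---|---|---|---|
| Tuesday's | 0.26 M | 1 equiv | 74 mM (held) | 2 mol% | 5 °C | the very flask that is asked about, followed so far |  |
| Thursday's | 0.39 M | 1 equiv | 74 mM (held) | 2 mol% | 0 °C | run made earlier |  |
| flask | 0.26 M | 1.00 equiv | 74 mM (held) | 2 mol% | 5 °C |  | 8.0 d |

| Tuesday's: time / h | Tuesday's: target / % | Thursday's: time / h | Thursday's: target / % |
|---|---|---|---|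
| 12.0 | 26 | 1.33 | 2 |
| 20.0 | 35 | 4.00 | 12 |
| 30.0 | 45 | 8.00 | 20 |
| 40.0 | 51 | 10.0 | 27 |
| 72.0 | 61 | 15.0 | 36 |
| 96.0 | 66 | 20.0 | 40 |
| 144 | 68 | 25.0 | 43 |

(standard deviation of a reading: 1.5 percentage points)

- theta: change nothing and wait 2.5 d more
- beta: at 8.0 d take out 90 % of the target then present, then wait 2.5 d
- gamma: at 8.0 d raise the temperature by 20 K, then wait 2.5 d
- zeta: at 8.0 d add free catalyst, 50.0 % of the amount charged, then wait 2.5 d

- removed target is counted in
- what was read earlier has a scatter of 1.5 percentage points, one standard deviation
- at the start none of the gas is in solution
- additions bring no volume worth counting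

- target, in percent of the starting material first charged, at 8.0 d
- what to do for the largest gain in target; "none" if nothing gains more than 2 percentage points (theta / beta / gamma / zeta / none)
- target present, with what was taken out counted in, in percent of the starting material first charged, after theta
- target present, with what was taken out counted in, in percent of the starting material first charged, after beta

1. Thursday's run speaks against your hunch. It is colder and more concentrated, yet it reads 43 % at 25.0 h and is already bending. The forecast says “the stall is more likely lost catalyst than equilibrium”, and I agree.

2. So I follow one catalyst molecule. At each fork it either turns over and returns, or it is lost. I assume both branches scale alike with the starting material, so the odds hold as the flask empties, and each catalyst makes a fixed count of target before it is lost.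

3. Tuesday's last reading, 68 % on a charge of 2 mol%, gives 34.0. This is N, target made per catalyst charged, the turnover number. It rests on a reading with a scatter of 1.5 percentage points, and it is a floor if some catalyst still works at that time.

4. If N holds, waiting adds little to Tuesday's flask, and taking out target opens no new turnovers. Option zeta adds catalyst worth 34.0 % of the charge, about equal to the 32.0 % that was not target at the last reading. N does not say how much of that arrives in the 2.5 d allowed.

5. The forecast, which I stand by, gives 69 % now, 69.5 % after theta, 70 % after beta, best zeta.

    starting material + reagent + free catalyst → free catalyst + target (k = 86.0 M⁻² h⁻¹, Ea = 44.0 kJ mol⁻¹)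
    second substrate + reagent + free catalyst → free catalyst + second product (k = 7.10 M⁻² h⁻¹, Ea = 59.0 kJ mol⁻¹)
    2 second substrate → homo dimer (k = 0.120 M⁻¹ h⁻¹, Ea = 71.0 kJ mol⁻¹)
    gas ⇌ reagent, rate k4*(csat - [reagent]) (kL = 8.50 h⁻¹)
    starting material + free catalyst → spent catalyst (k = 0.170 M⁻¹ h⁻¹, Ea = 65.0 kJ mol⁻¹)
    (constants at 5 °C)

The flask gives 71.5 % at 8.0 d, and 72.8 % after theta or 72.8 % after beta; the best is zeta, gaining 15 points. With 96.5 % of its catalyst spent, it made 37.0 target per catalyst spent. The odds at the fork from the equations, k1·c(reagent)/k5 with c(reagent) at 0.0740 M, come to 37.4. For the neighbour flask charged with 0.8 mol% of free catalyst, N gives 27.2 %. That neighbour flask stands at 29.7 % target, with 69.5 % of its starting material left.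

The numbers in the tables were computed with made-up constants.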